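## The problem

The target is a methylcyclohexene: C1'' carries the methyl group, C2'' is the alkene CH and C6'' the ring methylene. The other three ring carbons are contiguous stereocentres. C3'' carries C8 of a 7-hydroxyflavanone, C4'' a 2,4-dihydroxy-3-prenylbenzoyl group and C5'' a 2,4-dihydroxyphenyl ring, with C3''/C4'' cis and C4''/C5'' trans (3''S,4''R,5''S). C4'' is α to a ketone and can be left to follow from its neighbours, so the real stereochemical task in the ring is the 1,3-trans relation of the two aryl-bearing carbons. The fourth stereocentre, C2 of the flavanone (S), is insulated from the ring by an aromatic ring and has to be set by a reagent. Seven free phenols are present, and three groups limit the late steps: a prenyl group between two phenols (acid closes it to a chroman), a ketone flanked by two ortho-hydroxyaryl groups (acid ketalizes it), and a 2-arylchromanone whose C2–O bond opens under base and ionizes under acid. Two features make a short construction possible. First, the ortho oxygen of the C5'' aryl ring can be closed onto the C4'' carbonyl, to which it is trans, as a six-membered lactone, so that this ring, C5'', C4'' and the carbonyl are the atoms of a 7-oxygenated coumarin (C5'' = coumarin C4, C4'' = coumarin C3). C6''–C1''=C2'' is then the allyl unit of an allylsilane tethered through C3''. Second, the resorcinol ring on C3'' is symmetric about its bond to C3'' until its acyl carbon is attached, so its two oxygens and its two open positions need no early differentiation.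

## Retrosynthesis

Target 41 is traced to its heptakis-MOM ether 40, and 40 is cut at the flavanone C2–aryl bond into chromone 35 and boronic acid 39. The neighbouring cut, O1–C2 of a 2'-hydroxychalcone, would give both C2 epimers because the ring stereocentres are too far away to help. The conjugate arylation lets a chiral palladium catalyst choose the face, and 35 has no stereocentre in its pyranone. The forward step must tolerate a prenyl group and an ortho-alkoxy boronic acid.

Chromone 35 is traced through hydroxyacetophenone 33, its diol 32, bromide 30 and resorcinol 29 to the bis-silyl ether 28, so the chromone C2 carbon and the aryl–acetyl bond are both removed. The reason is the symmetry of the resorcinol ring. Carried as a bis-TBS ether it needs no masked ketone through the Lewis-acid and organolithium steps, where a ketal or a set of acetals on this ring would be ionized or attacked. After fluoride, monobromination can give only one product, and the acetyl group then differentiates the two hydroxyls by hydrogen bonding. The price is four routine late steps. The forward bromination must select a free resorcinol over MOM-protected rings and two trisubstituted alkenes.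

Ketone 28 is cut at the carbonyl–aryl bond into N-methoxy-N-methylamide 23 and aryllithium 27, made from 26. Amide 23 is the MOM ether of phenol 22, which is the aminolysis product of lactone 21. Compared with a Friedel–Crafts acylation of a prenylresorcinol or an aldehyde addition followed by oxidation, this uses the lactone carbonyl at the right oxidation level and releases the C5'' aryl oxygen only when it is needed. The forward step is a single addition to a hindered amide.

Lactone 21 is cut at C5''–C6'' to coumarin 19, in which C3 carries a 1-aryl-2-silyl-3-methylbut-3-enyl chain. Cutting C3''–C4'' and C5''–C6'' together would be the cycloaddition of a chalcone and an aryl diene, with its endo/exo and enantiofacial problems. Cutting C1''=C2'' would leave three stereocentres to be made in an open chain. The single cut chosen forms one bond and two stereocentres (C5'', C4'') from a flat coumarin and a side chain with two adjacent stereocentres, one of which (at silicon) is consumed. The forward reaction, conjugate allylation of a coumarin by a tethered allylsilane, has not been shown on a coumarin and must proceed with anti SE2' geometry.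

Coumarin 19 is cut at C3=C4 and at the ester C–O bond to aryl ester 17. Ester 17 comes from diazoketone 13 and salicylaldehyde 15 by Wolff rearrangement, and 13 from acid 11. The one-carbon homologation is accepted because 11 is the direct product of a [3,3] rearrangement and the added carbon becomes coumarin C3. The forward ring closure is an intramolecular aldol condensation of an unactivated aryl ester.

Acid 11 is cut at C3''–C2'' to allyl ester 9 (Ireland–Claisen), which is the ester of arylacetic acid 8 and allylic alcohol 3. The rearrangement sets both stereocentres at once: their relative configuration follows from enolate and alkene geometry in a chair, and their absolute configuration from a chiral boron enolate. Conjugate additions or allylic substitutions would set them one at a time. Ester 9 has no stereocentre.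

The building blocks are short. Acid 8 comes from 2-iodoresorcinol 4 by way of 5 and 7. Alcohol 3 comes from silylpropynol 1. Aldehyde 15 comes from 14, arene 26 from 24, and boronic acid 39 from 4-bromoresorcinol 36 by way of 37.

## Roads not taken

Alternative 1: The pyran ring is cut at O1–C2 and C3–C4. A salicylaldehyde that already carries the cyclohexene (A2), an orthoformate and the vinylphenol A3 would combine under a chiral phosphoric acid, the 4-methoxy ortho-quinone methide adding A3 to give the 2,4-cis 4-methoxyflavan A1. Two bonds and the C2 stereocentre are made in one convergent event. A2 would be one ortho-formylation away from resorcinol 29, which is shorter than steps 17 to 20 and 23 of the present route. In bond economy at the end this road is better. Its weak points are three. A1 is at the wrong oxidation level, and turning the C4 methyl ether into the ketone means oxidizing a benzylic position next to a prenyl group, a ring alkene and several electron-rich arenes. A3 is prone to acid-induced oligomerization under the conditions that generate the quinone methide. The three-component variant with a 4-alkoxy quinone methide is less supported than the two-component cycloaddition. It also leaves the cyclohexene unsolved. The chosen plan sets against it an arylation whose product is already the ketone, and a chalcone fallback.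

Alternative 2: The prenylresorcinol ring is cut at C1'–C2' and C5'–C6'. The ethynyl ketone A5 on C4'' and the 1,3-bis(silyloxy)diene A6 would combine in a formal [3+3] benzannulation to the aryl ketone A4. This avoids adding a hindered aryl nucleophile to a hindered acyl group, and no organolithium meets the molecule, so a ketone could sit on the other resorcinol ring from the start. In that respect it is better: the chosen plan must keep that ring carbonyl-free until after step 15 and pays for it with late steps. Against it, the benzannulation needs a strong Lewis acid in the presence of acetal protecting groups and the prenyl chain of A6. The C4'' hydrogen of ynone A5 is far more acidic than that of an amide. The regiochemistry must place the prenyl group between the two oxygens. A5 and A6 together cost more steps than the one-step preparation of 26 and the single addition of step 15. It gives no stereochemical advantage.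

Alternative 3: The ring is cut at C1''=C2''. A ruthenium carbene would join the vinyl group on C3'' and the methallyl group on C5'' of the acyclic amide A8 to give cyclohexene A7, which differs from 23 only in its aryl protecting groups. Ring-closing metathesis to a trisubstituted cyclohexene is the most reliable closure of all, and here this road is clearly better than a ring closure that has to be proposed as new. Its weakness lies before the closure: all three contiguous stereocentres, two of them bearing ortho-oxygenated aryl groups, must be set by acyclic stereocontrol, each in its own step, and C4'' has no ring to bias it. The chosen plan prepares only two stereocentres, both in one rearrangement, and lets the ring-forming step create C5'' and C4'' while the lactone delivers the aryl oxygen protected and the acyl group activated. The metathesis closure is kept as the fallback for the key step.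

Key step: step 11

Abbreviations: TBS = tert-butyldimethylsilyl; MOM = methoxymethyl; Ar° = 2,6-bis(tert-butyldimethylsilyloxy)phenyl. Compounds 1, 4, 14, 24 and 36 are taken to be commercial.

Assumption: the (R)-pyridine-oxazoline of step 23 is taken to give the (2S) flavanone 40; if the sense of induction were opposite, the antipodal ligand would be used with no other change. The bromoborane of step 6 is used as the enantiomer that delivers the (2R,3S) acid 11.

Step 1
Reactants: 1 3-(trimethylsilyl)prop-2-yn-1-ol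
Product: 3 (E)-2-methyl-3-(trimethylsilyl)prop-2-en-1-ol, via alkenylmagnesium chelate 2 (not isolated)
Conditions: MeMgBr (3 equiv), CuI (10 mol %), THF/Et2O, −10 → 25 °C; aq. NH4Cl
Reagents that add atoms: methylmagnesium bromide, C[Mg]Br
Why: Copper-catalysed anti carbomagnesiation of a propargylic alcohol: the alkoxide directs magnesium to C3 cis to the CH2O group and methyl to C2, so protonation leaves SiMe3 trans to CH2OH.

Step 2
Reactants: 4 2-iodobenzene-1,3-diol
Product: 5 2-iodo-1,3-bis(tert-butyldimethylsilyloxy)benzene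
Conditions: TBSCl (2.4 equiv), imidazole, DMF, 25 °C
Reagents that add atoms: tert-butyldimethylsilyl chloride, CC(C)(C)[Si](C)(C)Cl
Why: Standard silylation of both phenols. Silyl ethers are chosen because they tolerate the boron and aluminium Lewis acids of steps 6 and 11 and are later removed by fluoride without touching MOM ethers.

Step 3
Reactants: 5 2-iodo-1,3-bis(tert-butyldimethylsilyloxy)benzene
Product: 7 2-[2,6-bis(tert-butyldimethylsilyloxy)phenyl]ethan-1-ol, via arylmagnesium chloride 6 (not isolated)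
Conditions: i-PrMgCl·LiCl, THF, −20 → 0 °C; CuI (10 mol %), oxirane, −30 → 0 °C
Reagents that add atoms: oxirane, C1CO1
Why: Iodine–magnesium exchange avoids the oxygen-to-carbon silyl shift that an ortho-silyloxy aryllithium would undergo. Copper-catalysed opening of oxirane by the aryl Grignard reagent gives the 2-arylethanol.

Step 4
Reactants: 7 2-[2,6-bis(tert-butyldimethylsilyloxy)phenyl]ethan-1-ol
Product: 8 [2,6-bis(tert-butyldimethylsilyloxy)phenyl]acetic acid
Conditions: TEMPO (20 mol %), PhI(OAc)2 (2.2 equiv), MeCN/H2O, 25 °C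
Reagents that add atoms: water, O
Why: Oxoammonium oxidation of the primary alcohol through the aldehyde hydrate to the acid; aryl silyl ethers are inert.

Step 5
Reactants: 8 [2,6-bis(tert-butyldimethylsilyloxy)phenyl]acetic acid; 3 (E)-2-methyl-3-(trimethylsilyl)prop-2-en-1-ol
Product: 9 (E)-2-methyl-3-(trimethylsilyl)prop-2-en-1-yl [2,6-bis(tert-butyldimethylsilyloxy)phenyl]acetate
Conditions: EDC·HCl, DMAP (10 mol %), CH2Cl2, 0 → 25 °C
Reagents that add atoms: none
Why: Carbodiimide (Steglich) esterification of a primary allylic alcohol.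

Step 6
Reactants: 9 (E)-2-methyl-3-(trimethylsilyl)prop-2-en-1-yl [2,6-bis(tert-butyldimethylsilyloxy)phenyl]acetate
Product: 11 (2R,3S)-2-Ar°-4-methyl-3-(trimethylsilyl)pent-4-enoic acid, via boron enolate 10 (not isolated)
Conditions: trans-2-bromo-4,5-diphenyl-1,3-bis[3,5-bis(trifluoromethyl)phenylsulfonyl]-1,3,2-diazaborolidine (1.2 equiv, enantiomer giving the (2R,3S) acid), i-Pr2NEt, CH2Cl2, −78 °C; then −20 → 4 °C; aq. work-up
Reagents that add atoms: none
Why: Enantioselective Ireland–Claisen rearrangement of a chiral boron ester enolate. Soft enolization gives the enolate with the aryl group cis to O–B, and the chair with the aryl group and SiMe3 (trans to CH2O on the alkene) both equatorial gives the 2,3-syn acid. The sulfonamide ligands on boron select the enolate face and so fix the absolute configuration of both centres.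

Step 7
Reactants: 11 (2R,3S)-2-Ar°-4-methyl-3-(trimethylsilyl)pent-4-enoic acid
Product: 13 (3R,4S)-3-Ar°-1-diazo-5-methyl-4-(trimethylsilyl)hex-5-en-2-one, via acid chloride 12 (not isolated)
Conditions: 1-chloro-N,N,2-trimethylprop-1-en-1-amine, CH2Cl2, 0 → 25 °C; then CH2N2 (3 equiv), Et2O, 0 °C
Reagents that add atoms: diazomethane, C=[N+]=[N-]
Why: First half of an Arndt–Eistert homologation. The chloroenamine makes the acid chloride without HCl, which would protodesilylate the allylsilane. The twisted 2,6-disubstituted aryl group disfavours ketene formation, so the α-centre should keep its configuration.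

Step 8
Reactants: 14 2,4-dihydroxybenzaldehyde
Product: 15 2-hydroxy-4-(methoxymethoxy)benzaldehyde
Conditions: MOMCl (1.05 equiv), K2CO3, acetone, 0 → 25 °C
Reagents that add atoms: chloromethyl methyl ether, COCCl
Why: The 4-hydroxyl is the more acidic one and is not hydrogen-bonded to the aldehyde, so mono-alkylation takes place there.

Step 9
Reactants: 13 (3R,4S)-3-Ar°-1-diazo-5-methyl-4-(trimethylsilyl)hex-5-en-2-one; 15 2-hydroxy-4-(methoxymethoxy)benzaldehyde
Product: 17 2-formyl-5-(methoxymethoxy)phenyl (3S,4S)-3-Ar°-5-methyl-4-(trimethylsilyl)hex-5-enoate, via ketene 16 (not isolated)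
Conditions: PhCO2Ag (10 mol %), Et3N, THF, −25 → 25 °C, dark
Reagents that add atoms: none
Why: Silver-catalysed Wolff rearrangement. The stereocentre migrates with retention and the ketene is trapped by the phenol of 15 under amine catalysis, which gives the aryl ester directly.

Step 10
Reactants: 17 2-formyl-5-(methoxymethoxy)phenyl (3S,4S)-3-Ar°-5-methyl-4-(trimethylsilyl)hex-5-enoate
Product: 19 3-[(1R,2S)-1-Ar°-3-methyl-2-(trimethylsilyl)but-3-en-1-yl]-7-(methoxymethoxy)-2H-chromen-2-one, via lithium aldolate 18 (not isolated)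
Conditions: LiN(i-Pr)2 (1.1 equiv, added to 17), THF, −78 °C; then MsCl, Et3N, −78 → 25 °C
Reagents that add atoms: none
Why: Intramolecular aldol condensation, the ring-closing event of a Perkin-type coumarin synthesis. The aryl ester enolate adds to the ortho aldehyde through a six-membered transition state, and mesylation of the aldolate followed by E1cB elimination gives the coumarin. The allylsilane and its two stereocentres are not touched.

Step 11
Reactants: 19 3-[(1R,2S)-1-Ar°-3-methyl-2-(trimethylsilyl)but-3-en-1-yl]-7-(methoxymethoxy)-2H-chromen-2-one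
Product: 21 (6aR,7S,10aS)-7-Ar°-3-(methoxymethoxy)-9-methyl-6a,7,10,10a-tetrahydro-6H-benzo[c]chromen-6-one, via aluminium enolate 20 (not isolated)
Conditions: AlMe2Cl (2.5 equiv), CH2Cl2, −78 → −30 °C; MeOH, then aq. potassium sodium tartrate, −78 °C
Reagents that add atoms: none
Why: Proposed new method: AlMe2Cl binds the lactone carbonyl of 19 and the allylsilane adds through its terminal CH2 (C6'') to coumarin C4 in a 6-endo-trig conjugate addition, the developing positive charge at C1'' being stabilized by the C–Si bond, which chloride then cleaves to leave the alkene only at C1''=C2''; the closest known reaction type is the Lewis-acid intramolecular Hosomi–Sakurai conjugate allylation of cyclic enones by tethered allylsilanes, which has not been shown for a coumarin acceptor. The ring closes through a chair-like six-membered transition state in which the C–Si bond is axial and anti to the forming bond (anti SE2'), the only arrangement in which it overlaps with the allyl π system. With the (1R,2S) side chain this places the Ar° group on C7 axial and the coumarin aryl ring equatorial, so C10a (C5'') is formed with its aryl group trans to the C7 aryl group; the silicon-bearing stereocentre is therefore the controlling element for C10a. Aluminium enolate 20 is protonated at C6a (C4'') on the face away from the axial C7 aryl group, which is also axial protonation, and this gives the trans ring fusion with both lactone bonds equatorial. The step needs γ-regioselectivity, which ring size secures because α-attack would give a four-membered ring, and face selectivity at coumarin C4, which the stereospecific anti geometry secures. It also needs the allylsilane to survive until it cyclizes: AlMe2Cl scavenges protons, and the substrate carries only silyl ethers and one aryl MOM ether as other Lewis-basic groups.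

Step 12
Reactants: 21 (6aR,7S,10aS)-7-Ar°-3-(methoxymethoxy)-9-methyl-6a,7,10,10a-tetrahydro-6H-benzo[c]chromen-6-one
Product: 22 (1R,2S,6S)-2-Ar°-6-[2-hydroxy-4-(methoxymethoxy)phenyl]-N-methoxy-N,4-dimethylcyclohex-3-ene-1-carboxamide
Conditions: MeNH(OMe)·HCl, AlMe3 (5 equiv each), CH2Cl2, 0 → 25 °C
Reagents that add atoms: N,O-dimethylhydroxylamine hydrochloride, CNOC.Cl
Why: Aminolysis of an aryl lactone by an aluminium amide. The phenoxide is a good leaving group, the amide does not react further, and the α-centre is not enolized under these Lewis-acidic conditions.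

Step 13
Reactants: 22 (1R,2S,6S)-2-Ar°-6-[2-hydroxy-4-(methoxymethoxy)phenyl]-N-methoxy-N,4-dimethylcyclohex-3-ene-1-carboxamide
Product: 23 (1R,2S,6S)-2-Ar°-6-[2,4-bis(methoxymethoxy)phenyl]-N-methoxy-N,4-dimethylcyclohex-3-ene-1-carboxamide
Conditions: MOMCl, i-Pr2NEt, CH2Cl2, 0 → 25 °C
Reagents that add atoms: chloromethyl methyl ether, COCCl
Why: O-alkylation of the phenol, which prevents relactonization and completes the protection of this ring.

Step 14
Reactants: 24 1,3-bis(methoxymethoxy)benzene
Product: 26 1,3-bis(methoxymethoxy)-2-(3-methylbut-2-en-1-yl)benzene, via 2-lithio arene 25 (not isolated)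
Conditions: n-BuLi, THF, 0 °C; CuI (10 mol %), prenyl bromide, −78 → 0 °C
Reagents that add atoms: 1-bromo-3-methylbut-2-ene, CC(C)=CCBr
Why: Directed ortho-metalation between the two MOM ethers and copper-mediated SN2 allylation.

Step 15
Reactants: 26 1,3-bis(methoxymethoxy)-2-(3-methylbut-2-en-1-yl)benzene; 23 (1R,2S,6S)-2-Ar°-6-[2,4-bis(methoxymethoxy)phenyl]-N-methoxy-N,4-dimethylcyclohex-3-ene-1-carboxamide
Product: 28 [2,4-bis(methoxymethoxy)-3-(3-methylbut-2-en-1-yl)phenyl][(1R,2S,6S)-2-Ar°-6-[2,4-bis(methoxymethoxy)phenyl]-4-methylcyclohex-3-en-1-yl]methanone, via aryllithium 27 (not isolated)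
Conditions: 26 (2.5 equiv), n-BuLi, TMEDA, THF, −20 → 0 °C; then 23, −78 → −20 °C; aq. NH4Cl
Reagents that add atoms: none
Why: A second directed ortho-metalation (position 4 is the only site next to a MOM ether) and addition of the aryllithium to the N-methoxy-N-methylamide. The chelated tetrahedral intermediate collapses only on work-up, so a single addition occurs, and the aryl silyl ethers are inert at low temperature.

Step 16
Reactants: 28 [2,4-bis(methoxymethoxy)-3-(3-methylbut-2-en-1-yl)phenyl][(1R,2S,6S)-2-Ar°-6-[2,4-bis(methoxymethoxy)phenyl]-4-methylcyclohex-3-en-1-yl]methanone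
Product: 29 [2,4-bis(methoxymethoxy)-3-(3-methylbut-2-en-1-yl)phenyl][(1R,2S,6S)-6-[2,4-bis(methoxymethoxy)phenyl]-2-(2,6-dihydroxyphenyl)-4-methylcyclohex-3-en-1-yl]methanone
Conditions: Bu4NF (2.4 equiv), AcOH (2.4 equiv), THF, 0 °C
Reagents that add atoms: none
Why: Fluoride cleavage of the two aryl silyl ethers, buffered so that the phenoxides do not enolize the ketone. MOM ethers are untouched.

Step 17
Reactants: 29 [2,4-bis(methoxymethoxy)-3-(3-methylbut-2-en-1-yl)phenyl][(1R,2S,6S)-6-[2,4-bis(methoxymethoxy)phenyl]-2-(2,6-dihydroxyphenyl)-4-methylcyclohex-3-en-1-yl]methanone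
Product: 30 [2,4-bis(methoxymethoxy)-3-(3-methylbut-2-en-1-yl)phenyl][(1R,2S,6S)-6-[2,4-bis(methoxymethoxy)phenyl]-2-(3-bromo-2,6-dihydroxyphenyl)-4-methylcyclohex-3-en-1-yl]methanone
Conditions: NBS (1.0 equiv), CH2Cl2, −78 °C
Reagents that add atoms: N-bromosuccinimide, O=C1CCC(=O)N1Br
Why: Electrophilic aromatic bromination. At −78 °C the free resorcinol is far more nucleophilic than the MOM-protected rings and the two trisubstituted alkenes, and its two open positions are equivalent, so only one regioisomer can form.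

Step 18
Reactants: 30 [2,4-bis(methoxymethoxy)-3-(3-methylbut-2-en-1-yl)phenyl][(1R,2S,6S)-6-[2,4-bis(methoxymethoxy)phenyl]-2-(3-bromo-2,6-dihydroxyphenyl)-4-methylcyclohex-3-en-1-yl]methanone
Product: 32 [2,4-bis(methoxymethoxy)-3-(3-methylbut-2-en-1-yl)phenyl][(1R,2S,6S)-2-(3-acetyl-2,6-dihydroxyphenyl)-6-[2,4-bis(methoxymethoxy)phenyl]-4-methylcyclohex-3-en-1-yl]methanone, via enol ether 31 (not isolated)
Conditions: tributyl(1-ethoxyvinyl)stannane, Pd(PPh3)4 (5 mol %), toluene, 100 °C; then pyridinium p-toluenesulfonate, acetone/H2O, 25 °C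
Reagents that add atoms: tributyl(1-ethoxyvinyl)stannane, CCCC[Sn](CCCC)(CCCC)C(=C)OCC; water, O
Why: Migita–Kosugi–Stille coupling with an acetyl anion equivalent, then mild hydrolysis of the enol ether. Free phenols, MOM ethers and the prenyl group are tolerated.

Step 19
Reactants: 32 [2,4-bis(methoxymethoxy)-3-(3-methylbut-2-en-1-yl)phenyl][(1R,2S,6S)-2-(3-acetyl-2,6-dihydroxyphenyl)-6-[2,4-bis(methoxymethoxy)phenyl]-4-methylcyclohex-3-en-1-yl]methanone
Product: 33 [2,4-bis(methoxymethoxy)-3-(3-methylbut-2-en-1-yl)phenyl][(1R,2S,6S)-2-[3-acetyl-2-hydroxy-6-(methoxymethoxy)phenyl]-6-[2,4-bis(methoxymethoxy)phenyl]-4-methylcyclohex-3-en-1-yl]methanone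
Conditions: MOMCl (1.1 equiv), K2CO3, acetone, 25 °C
Reagents that add atoms: chloromethyl methyl ether, COCCl
Why: The hydroxyl ortho to the acetyl group is held in a hydrogen bond, so one equivalent of MOMCl alkylates the other one, as with 2,4-dihydroxyacetophenone itself.

Step 20
Reactants: 33 [2,4-bis(methoxymethoxy)-3-(3-methylbut-2-en-1-yl)phenyl][(1R,2S,6S)-2-[3-acetyl-2-hydroxy-6-(methoxymethoxy)phenyl]-6-[2,4-bis(methoxymethoxy)phenyl]-4-methylcyclohex-3-en-1-yl]methanone
Product: 35 8-[(1S,5S,6R)-6-[2,4-bis(methoxymethoxy)-3-(3-methylbut-2-en-1-yl)benzoyl]-5-[2,4-bis(methoxymethoxy)phenyl]-3-methylcyclohex-2-en-1-yl]-7-(methoxymethoxy)-4H-chromen-4-one, via enaminone 34 (not isolated)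
Conditions: Me2NCH(OMe)2, toluene, 90 °C; then AcOH, 60 °C
Reagents that add atoms: N,N-dimethylformamide dimethyl acetal, COC(OC)N(C)C
Why: Condensation of the methyl ketone with the formamide acetal gives the enaminone, which cyclizes by conjugate addition of the phenol and loss of dimethylamine (standard chromone synthesis). The other ketone has only a tertiary α-carbon and does not condense.

Step 21
Reactants: 36 4-bromobenzene-1,3-diol
Product: 37 1-bromo-2,4-bis(methoxymethoxy)benzene
Conditions: MOMCl (2.5 equiv), i-Pr2NEt, CH2Cl2, 0 → 25 °C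
Reagents that add atoms: chloromethyl methyl ether, COCCl
Why: O-alkylation of both phenols.

Step 22
Reactants: 37 1-bromo-2,4-bis(methoxymethoxy)benzene
Product: 39 [2,4-bis(methoxymethoxy)phenyl]boronic acid, via aryllithium 38 (not isolated)
Conditions: n-BuLi, THF, −78 °C; B(Oi-Pr)3; aq. NH4Cl
Reagents that add atoms: triisopropyl borate, CC(C)OB(OC(C)C)OC(C)C; water, O
Why: Bromine–lithium exchange, borylation and hydrolysis of the borate.

Step 23
Reactants: 35 8-[(1S,5S,6R)-6-[2,4-bis(methoxymethoxy)-3-(3-methylbut-2-en-1-yl)benzoyl]-5-[2,4-bis(methoxymethoxy)phenyl]-3-methylcyclohex-2-en-1-yl]-7-(methoxymethoxy)-4H-chromen-4-one; 39 [2,4-bis(methoxymethoxy)phenyl]boronic acid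
Product: 40 (2S)-8-[(1S,5S,6R)-6-[2,4-bis(methoxymethoxy)-3-(3-methylbut-2-en-1-yl)benzoyl]-5-[2,4-bis(methoxymethoxy)phenyl]-3-methylcyclohex-2-en-1-yl]-2-[2,4-bis(methoxymethoxy)phenyl]-7-(methoxymethoxy)-2,3-dihydro-4H-chromen-4-one
Conditions: Pd(OCOCF3)2 (10 mol %), (R)-4-tert-butyl-2-(pyridin-2-yl)-4,5-dihydrooxazole (12 mol %), NH4PF6 (30 mol %), H2O (5 equiv), 39 (3 equiv), ClCH2CH2Cl, 60 °C
Reagents that add atoms: none
Why: Palladium-catalysed asymmetric conjugate addition of an arylboronic acid to a chromone. The cationic aryl–palladium species inserts the C2=C3 bond on the face set by the pyridine-oxazoline ligand and the palladium enolate is protonated, so C2 is set by the catalyst and not by the remote ring stereocentres. The metal stays divalent throughout, and the prenyl group is shielded on both sides by MOM ethers.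

Step 24
Reactants: 40 (2S)-8-[(1S,5S,6R)-6-[2,4-bis(methoxymethoxy)-3-(3-methylbut-2-en-1-yl)benzoyl]-5-[2,4-bis(methoxymethoxy)phenyl]-3-methylcyclohex-2-en-1-yl]-2-[2,4-bis(methoxymethoxy)phenyl]-7-(methoxymethoxy)-2,3-dihydro-4H-chromen-4-one
Product: 41 (2S)-8-[(1S,5S,6R)-6-[2,4-dihydroxy-3-(3-methylbut-2-en-1-yl)benzoyl]-5-(2,4-dihydroxyphenyl)-3-methylcyclohex-2-en-1-yl]-2-(2,4-dihydroxyphenyl)-7-hydroxy-2,3-dihydro-4H-chromen-4-one
Conditions: 3 M aq. HCl, MeOH, 45 °C
Reagents that add atoms: none
Why: Acid-catalysed acetal exchange removes all seven MOM ethers as dimethoxymethane. The conditions are kept mild because of the prenyl group, the ketone and C2 of the flavanone.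

Compound list

1 | 3-(trimethylsilyl)prop-2-yn-1-ol | C[Si](C)(C)C#CCO | starting material
2 | bromomagnesium (E)-3-(bromomagnesio)-2-methyl-3-(trimethylsilyl)prop-2-en-1-olate (Mg on C3 cis to CH2O) | C[Si](C)(C)/C([Mg]Br)=C(\C)CO[Mg]Br | intermediate (not isolated)
3 | (E)-2-methyl-3-(trimethylsilyl)prop-2-en-1-ol (SiMe3 trans to CH2OH) | C[Si](C)(C)/C=C(\C)CO | intermediate
4 | 2-iodobenzene-1,3-diol | Oc1cccc(O)c1I | starting material
5 | 2-iodo-1,3-bis(tert-butyldimethylsilyloxy)benzene | CC(C)(C)[Si](C)(C)Oc1cccc(O[Si](C)(C)C(C)(C)C)c1I | intermediate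
6 | [2,6-bis(tert-butyldimethylsilyloxy)phenyl]magnesium chloride | CC(C)(C)[Si](C)(C)Oc1cccc(O[Si](C)(C)C(C)(C)C)c1[Mg]Cl | intermediate (not isolated)
7 | 2-[2,6-bis(tert-butyldimethylsilyloxy)phenyl]ethan-1-ol | CC(C)(C)[Si](C)(C)Oc1cccc(O[Si](C)(C)C(C)(C)C)c1CCO | intermediate
8 | [2,6-bis(tert-butyldimethylsilyloxy)phenyl]acetic acid | CC(C)(C)[Si](C)(C)Oc1cccc(O[Si](C)(C)C(C)(C)C)c1CC(=O)O | intermediate
9 | (E)-2-methyl-3-(trimethylsilyl)prop-2-en-1-yl [2,6-bis(tert-butyldimethylsilyloxy)phenyl]acetate | C[Si](C)(C)/C=C(\C)COC(=O)Cc1c(O[Si](C)(C)C(C)(C)C)cccc1O[Si](C)(C)C(C)(C)C | intermediate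
10 | O-boryl ketene acetal of 9 with the trans-4,5-diphenyl-1,3-bis[3,5-bis(trifluoromethyl)phenylsulfonyl]-1,3,2-diazaborolidin-2-yl group on oxygen and the aryl group cis to O–B (one enantiomer; diazaborolidine stereochemistry not shown) | C[Si](C)(C)/C=C(\C)CO/C(OB1N(S(=O)(=O)c2cc(C(F)(F)F)cc(C(F)(F)F)c2)C(c2ccccc2)C(c2ccccc2)N1S(=O)(=O)c1cc(C(F)(F)F)cc(C(F)(F)F)c1)=C/c1c(O[Si](C)(C)C(C)(C)C)cccc1O[Si](C)(C)C(C)(C)C | intermediate (not isolated)
11 | (2R,3S)-2-[2,6-bis(tert-butyldimethylsilyloxy)phenyl]-4-methyl-3-(trimethylsilyl)pent-4-enoic acid | OC(=O)[C@@H](c1c(O[Si](C)(C)C(C)(C)C)cccc1O[Si](C)(C)C(C)(C)C)[C@H]([Si](C)(C)C)C(C)=C | intermediate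
12 | (2S,3S)-2-[2,6-bis(tert-butyldimethylsilyloxy)phenyl]-4-methyl-3-(trimethylsilyl)pent-4-enoyl chloride | ClC(=O)[C@@H](c1c(O[Si](C)(C)C(C)(C)C)cccc1O[Si](C)(C)C(C)(C)C)[C@H]([Si](C)(C)C)C(C)=C | intermediate (not isolated)
13 | (3R,4S)-3-[2,6-bis(tert-butyldimethylsilyloxy)phenyl]-1-diazo-5-methyl-4-(trimethylsilyl)hex-5-en-2-one | [N-]=[N+]=CC(=O)[C@@H](c1c(O[Si](C)(C)C(C)(C)C)cccc1O[Si](C)(C)C(C)(C)C)[C@H]([Si](C)(C)C)C(C)=C | intermediate
14 | 2,4-dihydroxybenzaldehyde | O=Cc1ccc(O)cc1O | starting material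
15 | 2-hydroxy-4-(methoxymethoxy)benzaldehyde | O=Cc1ccc(OCOC)cc1O | intermediate
16 | (3S,4S)-3-[2,6-bis(tert-butyldimethylsilyloxy)phenyl]-5-methyl-4-(trimethylsilyl)hexa-1,5-dien-1-one (ketene) | O=C=C[C@@H](c1c(O[Si](C)(C)C(C)(C)C)cccc1O[Si](C)(C)C(C)(C)C)[C@H]([Si](C)(C)C)C(C)=C | intermediate (not isolated)
17 | 2-formyl-5-(methoxymethoxy)phenyl (3S,4S)-3-[2,6-bis(tert-butyldimethylsilyloxy)phenyl]-5-methyl-4-(trimethylsilyl)hex-5-enoate | O=Cc1ccc(OCOC)cc1OC(=O)C[C@@H](c1c(O[Si](C)(C)C(C)(C)C)cccc1O[Si](C)(C)C(C)(C)C)[C@H]([Si](C)(C)C)C(C)=C | intermediate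
18 | lithium 3-[(1S,2S)-1-[2,6-bis(tert-butyldimethylsilyloxy)phenyl]-3-methyl-2-(trimethylsilyl)but-3-en-1-yl]-7-(methoxymethoxy)-2-oxo-3,4-dihydro-2H-chromen-4-olate (mixture at C3 and C4 of the lactone ring) | [Li]OC1c2ccc(OCOC)cc2OC(=O)C1[C@@H](c1c(O[Si](C)(C)C(C)(C)C)cccc1O[Si](C)(C)C(C)(C)C)[C@H]([Si](C)(C)C)C(C)=C | intermediate (not isolated)
19 | 3-[(1R,2S)-1-[2,6-bis(tert-butyldimethylsilyloxy)phenyl]-3-methyl-2-(trimethylsilyl)but-3-en-1-yl]-7-(methoxymethoxy)-2H-chromen-2-one | O=C1Oc2cc(OCOC)ccc2C=C1[C@@H](c1c(O[Si](C)(C)C(C)(C)C)cccc1O[Si](C)(C)C(C)(C)C)[C@H]([Si](C)(C)C)C(C)=C | intermediate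
20 | (7R,10aR)-7-[2,6-bis(tert-butyldimethylsilyloxy)phenyl]-6-[(dimethylalumanyl)oxy]-3-(methoxymethoxy)-9-methyl-10,10a-dihydro-7H-benzo[c]chromene (aluminium enolate of 21) | C[Al](C)OC1=C2[C@@H](c3c(O[Si](C)(C)C(C)(C)C)cccc3O[Si](C)(C)C(C)(C)C)C=C(C)C[C@@H]2c2ccc(OCOC)cc2O1 | intermediate (not isolated)
21 | (6aR,7S,10aS)-7-[2,6-bis(tert-butyldimethylsilyloxy)phenyl]-3-(methoxymethoxy)-9-methyl-6a,7,10,10a-tetrahydro-6H-benzo[c]chromen-6-one | O=C1Oc2cc(OCOC)ccc2[C@H]2CC(C)=C[C@H](c3c(O[Si](C)(C)C(C)(C)C)cccc3O[Si](C)(C)C(C)(C)C)[C@H]12 | intermediate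
22 | (1R,2S,6S)-2-[2,6-bis(tert-butyldimethylsilyloxy)phenyl]-6-[2-hydroxy-4-(methoxymethoxy)phenyl]-N-methoxy-N,4-dimethylcyclohex-3-ene-1-carboxamide | CON(C)C(=O)[C@H]1[C@@H](c2c(O[Si](C)(C)C(C)(C)C)cccc2O[Si](C)(C)C(C)(C)C)C=C(C)C[C@@H]1c1ccc(OCOC)cc1O | intermediate
23 | (1R,2S,6S)-2-[2,6-bis(tert-butyldimethylsilyloxy)phenyl]-6-[2,4-bis(methoxymethoxy)phenyl]-N-methoxy-N,4-dimethylcyclohex-3-ene-1-carboxamide | CON(C)C(=O)[C@H]1[C@@H](c2c(O[Si](C)(C)C(C)(C)C)cccc2O[Si](C)(C)C(C)(C)C)C=C(C)C[C@@H]1c1ccc(OCOC)cc1OCOC | intermediate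
24 | 1,3-bis(methoxymethoxy)benzene | COCOc1cccc(OCOC)c1 | starting material
25 | [2,6-bis(methoxymethoxy)phenyl]lithium | [Li]c1c(OCOC)cccc1OCOC | intermediate (not isolated)
26 | 1,3-bis(methoxymethoxy)-2-(3-methylbut-2-en-1-yl)benzene | CC(C)=CCc1c(OCOC)cccc1OCOC | intermediate
27 | [2,4-bis(methoxymethoxy)-3-(3-methylbut-2-en-1-yl)phenyl]lithium | [Li]c1ccc(OCOC)c(CC=C(C)C)c1OCOC | intermediate (not isolated)
28 | [2,4-bis(methoxymethoxy)-3-(3-methylbut-2-en-1-yl)phenyl][(1R,2S,6S)-2-[2,6-bis(tert-butyldimethylsilyloxy)phenyl]-6-[2,4-bis(methoxymethoxy)phenyl]-4-methylcyclohex-3-en-1-yl]methanone | CC(C)=CCc1c(OCOC)ccc(C(=O)[C@H]2[C@@H](c3c(O[Si](C)(C)C(C)(C)C)cccc3O[Si](C)(C)C(C)(C)C)C=C(C)C[C@@H]2c2ccc(OCOC)cc2OCOC)c1OCOC | intermediate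
29 | [2,4-bis(methoxymethoxy)-3-(3-methylbut-2-en-1-yl)phenyl][(1R,2S,6S)-6-[2,4-bis(methoxymethoxy)phenyl]-2-(2,6-dihydroxyphenyl)-4-methylcyclohex-3-en-1-yl]methanone | CC(C)=CCc1c(OCOC)ccc(C(=O)[C@H]2[C@@H](c3c(O)cccc3O)C=C(C)C[C@@H]2c2ccc(OCOC)cc2OCOC)c1OCOC | intermediate
30 | [2,4-bis(methoxymethoxy)-3-(3-methylbut-2-en-1-yl)phenyl][(1R,2S,6S)-6-[2,4-bis(methoxymethoxy)phenyl]-2-(3-bromo-2,6-dihydroxyphenyl)-4-methylcyclohex-3-en-1-yl]methanone | CC(C)=CCc1c(OCOC)ccc(C(=O)[C@H]2[C@@H](c3c(O)c(Br)ccc3O)C=C(C)C[C@@H]2c2ccc(OCOC)cc2OCOC)c1OCOC | intermediate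
31 | [2,4-bis(methoxymethoxy)-3-(3-methylbut-2-en-1-yl)phenyl][(1R,2S,6S)-6-[2,4-bis(methoxymethoxy)phenyl]-2-[3-(1-ethoxyethenyl)-2,6-dihydroxyphenyl]-4-methylcyclohex-3-en-1-yl]methanone | CC(C)=CCc1c(OCOC)ccc(C(=O)[C@H]2[C@@H](c3c(O)c(C(=C)OCC)ccc3O)C=C(C)C[C@@H]2c2ccc(OCOC)cc2OCOC)c1OCOC | intermediate (not isolated)
32 | [2,4-bis(methoxymethoxy)-3-(3-methylbut-2-en-1-yl)phenyl][(1R,2S,6S)-2-(3-acetyl-2,6-dihydroxyphenyl)-6-[2,4-bis(methoxymethoxy)phenyl]-4-methylcyclohex-3-en-1-yl]methanone | CC(C)=CCc1c(OCOC)ccc(C(=O)[C@H]2[C@@H](c3c(O)c(C(C)=O)ccc3O)C=C(C)C[C@@H]2c2ccc(OCOC)cc2OCOC)c1OCOC | intermediate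
33 | [2,4-bis(methoxymethoxy)-3-(3-methylbut-2-en-1-yl)phenyl][(1R,2S,6S)-2-[3-acetyl-2-hydroxy-6-(methoxymethoxy)phenyl]-6-[2,4-bis(methoxymethoxy)phenyl]-4-methylcyclohex-3-en-1-yl]methanone | CC(C)=CCc1c(OCOC)ccc(C(=O)[C@H]2[C@@H](c3c(O)c(C(C)=O)ccc3OCOC)C=C(C)C[C@@H]2c2ccc(OCOC)cc2OCOC)c1OCOC | intermediate
34 | [2,4-bis(methoxymethoxy)-3-(3-methylbut-2-en-1-yl)phenyl][(1R,2S,6S)-6-[2,4-bis(methoxymethoxy)phenyl]-2-[3-[(E)-3-(dimethylamino)prop-2-enoyl]-2-hydroxy-6-(methoxymethoxy)phenyl]-4-methylcyclohex-3-en-1-yl]methanone | CC(C)=CCc1c(OCOC)ccc(C(=O)[C@H]2[C@@H](c3c(O)c(C(=O)/C=C/N(C)C)ccc3OCOC)C=C(C)C[C@@H]2c2ccc(OCOC)cc2OCOC)c1OCOC | intermediate (not isolated)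
35 | 8-[(1S,5S,6R)-6-[2,4-bis(methoxymethoxy)-3-(3-methylbut-2-en-1-yl)benzoyl]-5-[2,4-bis(methoxymethoxy)phenyl]-3-methylcyclohex-2-en-1-yl]-7-(methoxymethoxy)-4H-chromen-4-one | CC(C)=CCc1c(OCOC)ccc(C(=O)[C@H]2[C@@H](c3c(OCOC)ccc4c3OC=CC4=O)C=C(C)C[C@@H]2c2ccc(OCOC)cc2OCOC)c1OCOC | intermediate
36 | 4-bromobenzene-1,3-diol | Oc1ccc(Br)c(O)c1 | starting material
37 | 1-bromo-2,4-bis(methoxymethoxy)benzene | COCOc1ccc(Br)c(OCOC)c1 | intermediate
38 | [2,4-bis(methoxymethoxy)phenyl]lithium | [Li]c1ccc(OCOC)cc1OCOC | intermediate (not isolated)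
39 | [2,4-bis(methoxymethoxy)phenyl]boronic acid | OB(O)c1ccc(OCOC)cc1OCOC | intermediate
40 | (2S)-8-[(1S,5S,6R)-6-[2,4-bis(methoxymethoxy)-3-(3-methylbut-2-en-1-yl)benzoyl]-5-[2,4-bis(methoxymethoxy)phenyl]-3-methylcyclohex-2-en-1-yl]-2-[2,4-bis(methoxymethoxy)phenyl]-7-(methoxymethoxy)-2,3-dihydro-4H-chromen-4-one | CC(C)=CCc1c(OCOC)ccc(C(=O)[C@H]2[C@@H](c3c(OCOC)ccc4c3O[C@H](c3ccc(OCOC)cc3OCOC)CC4=O)C=C(C)C[C@@H]2c2ccc(OCOC)cc2OCOC)c1OCOC | intermediate
41 | (2S)-8-[(1S,5S,6R)-6-[2,4-dihydroxy-3-(3-methylbut-2-en-1-yl)benzoyl]-5-(2,4-dihydroxyphenyl)-3-methylcyclohex-2-en-1-yl]-2-(2,4-dihydroxyphenyl)-7-hydroxy-2,3-dihydro-4H-chromen-4-one | CC(C)=CCc1c(O)ccc(C(=O)[C@H]2[C@@H](c3c(O)ccc4c3O[C@H](c3ccc(O)cc3O)CC4=O)C=C(C)C[C@@H]2c2ccc(O)cc2O)c1O | target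

Total step count: 24. Longest linear sequence: 19 steps (4 → 5 → 7 → 8 → 9 → 11 → 13 → 17 → 19 → 21 → 22 → 23 → 28 → 29 → 30 → 32 → 33 → 35 → 40 → 41).

Least certain steps

Step 11 (key step, proposed new method). Two things are most likely to go wrong. A 3-alkyl-7-alkoxycoumarin may be too weak an acceptor, so that protodesilylation of the allylsilane or methyl transfer from aluminium outruns cyclization. Or closure through a boat-like arrangement may erode the face selectivity at coumarin C4. The fallback uses only known reaction types and sets out from 19. Protodesilylation with CF3CO2H in CH2Cl2 (protonation at the terminal CH2, loss of silicon) would give 3-[(1R)-1-Ar°-3-methylbut-2-en-1-yl]-7-(methoxymethoxy)-2H-chromen-2-one F1. Copper-mediated conjugate addition of 2-methylallylmagnesium chloride (CuI, Me3SiCl, THF, −78 °C) and protonation to the trans lactone would give (3R,4S)-3-[(1S)-1-Ar°-3-methylbut-2-en-1-yl]-7-(methoxymethoxy)-4-(2-methylprop-2-en-1-yl)-3,4-dihydro-2H-chromen-2-one F2. Ring-closing metathesis of the methallyl and isopropylidene alkenes with the second-generation Grubbs catalyst RuCl2(=CHPh)(H2IMes)(PCy3) would come back to the route at 21. The face selectivity of the intermolecular addition rests only on 1,2-induction from the side-chain stereocentre and is the weak point of this detour.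

Step 6. The bulky boron reagent may enolize the ester slowly next to the 2,6-disilyloxyphenyl group, the enolate geometry may be less uniform than required, and the rearrangement at low temperature may be slow, so that conversion or enantiomeric purity is poor. The fallback sets out from 9. An Ireland–Claisen rearrangement through the potassium enolate and silyl ketene acetal (KN(SiMe3)2, Me3SiCl, toluene, −78 → 25 °C) would give the racemic syn acid rac-(2R*,3S*)-2-Ar°-4-methyl-3-(trimethylsilyl)pent-4-enoic acid F3. Crystallization with the 1-phenylethanamine enantiomer that selects the (2R,3S) acid would give the salt 1-phenylethanaminium (2R,3S)-2-Ar°-4-methyl-3-(trimethylsilyl)pent-4-enoate F4, and acidification returns to the route at 11.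

Step 10. The amide base may add to the aldehyde, or the aryl ester enolate may expel the aryloxide as a ketene before it closes, so that the ester is cleaved. The fallback sets out from 13 and separates the aldol from the lactonization. Wolff rearrangement in methanol would give methyl (3S,4S)-3-Ar°-5-methyl-4-(trimethylsilyl)hex-5-enoate F5. Its lithium enolate would be added to 2-(tert-butyldimethylsilyloxy)-4-(methoxymethoxy)benzaldehyde F6 (from 15, TBSCl, imidazole) to give the aldol methyl (3S,4S)-3-Ar°-2-{hydroxy[2-(tert-butyldimethylsilyloxy)-4-(methoxymethoxy)phenyl]methyl}-5-methyl-4-(trimethylsilyl)hex-5-enoate F7. Fluoride would release the phenoxide, which lactonizes to 3-[(1S,2S)-1-Ar°-3-methyl-2-(trimethylsilyl)but-3-en-1-yl]-4-hydroxy-7-(methoxymethoxy)-3,4-dihydro-2H-chromen-2-one F8. Mesylation and elimination return to the route at 19.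

Step 23. The electron-rich ortho-alkoxy boronic acid may undergo protodeboronation faster than transmetalation and insertion, so that the chromone is recovered. The fallback sets out from 33 and builds the pyranone by the chalcone route. Claisen–Schmidt condensation with 2,4-bis(methoxymethoxy)benzaldehyde F9 (from 14, MOMCl, NaH) would give the chalcone [2,4-bis(methoxymethoxy)-3-(3-methylbut-2-en-1-yl)phenyl][(1R,2S,6S)-2-[3-[(E)-3-[2,4-bis(methoxymethoxy)phenyl]prop-2-enoyl]-2-hydroxy-6-(methoxymethoxy)phenyl]-6-[2,4-bis(methoxymethoxy)phenyl]-4-methylcyclohex-3-en-1-yl]methanone F10. Cyclization with NaOAc in ethanol would give 40 together with its (2R) epimer, the (2R)-diastereomer of 40 F11. The two are diastereomers and separable, and F11 can be returned to F10 with base and cyclized again. The route is rejoined at 40.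

Step 24. Acid may trigger cyclization of the prenyl group onto a neighbouring phenol, ketal formation between the C4'' ketone and the phenols on the C3'' and C5'' aryl rings, or ionization of the C2–O bond of the flavanone with loss of configuration. The fallback sets out from 40 and avoids protic acid. Me3SiOSO2CF3 and 2,2'-bipyridyl in CH2Cl2 at 0 °C would convert the aryl MOM ethers into the heptakis(trimethylsilyl) ether of 41 F12, which is hydrolysed with neutral aqueous methanol to 41.

Further compounds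

F1 | step 11 | 3-[(1R)-1-[2,6-bis(tert-butyldimethylsilyloxy)phenyl]-3-methylbut-2-en-1-yl]-7-(methoxymethoxy)-2H-chromen-2-one | O=C1Oc2cc(OCOC)ccc2C=C1[C@@H](c1c(O[Si](C)(C)C(C)(C)C)cccc1O[Si](C)(C)C(C)(C)C)C=C(C)C
F2 | step 11 | (3R,4S)-3-[(1S)-1-[2,6-bis(tert-butyldimethylsilyloxy)phenyl]-3-methylbut-2-en-1-yl]-7-(methoxymethoxy)-4-(2-methylprop-2-en-1-yl)-3,4-dihydro-2H-chromen-2-one | O=C1Oc2cc(OCOC)ccc2[C@@H](CC(C)=C)[C@@H]1[C@@H](c1c(O[Si](C)(C)C(C)(C)C)cccc1O[Si](C)(C)C(C)(C)C)C=C(C)C
F3 | step 6 | rac-(2R*,3S*)-2-[2,6-bis(tert-butyldimethylsilyloxy)phenyl]-4-methyl-3-(trimethylsilyl)pent-4-enoic acid (racemate; one enantiomer drawn) | OC(=O)[C@@H](c1c(O[Si](C)(C)C(C)(C)C)cccc1O[Si](C)(C)C(C)(C)C)[C@H]([Si](C)(C)C)C(C)=C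
F4 | step 6 | 1-phenylethanaminium (2R,3S)-2-[2,6-bis(tert-butyldimethylsilyloxy)phenyl]-4-methyl-3-(trimethylsilyl)pent-4-enoate (single diastereomer; amine stereochemistry not shown) | CC([NH3+])c1ccccc1.[O-]C(=O)[C@@H](c1c(O[Si](C)(C)C(C)(C)C)cccc1O[Si](C)(C)C(C)(C)C)[C@H]([Si](C)(C)C)C(C)=C
F5 | step 10 | methyl (3S,4S)-3-[2,6-bis(tert-butyldimethylsilyloxy)phenyl]-5-methyl-4-(trimethylsilyl)hex-5-enoate | COC(=O)C[C@@H](c1c(O[Si](C)(C)C(C)(C)C)cccc1O[Si](C)(C)C(C)(C)C)[C@H]([Si](C)(C)C)C(C)=C
F6 | step 10 | 2-(tert-butyldimethylsilyloxy)-4-(methoxymethoxy)benzaldehyde | O=Cc1ccc(OCOC)cc1O[Si](C)(C)C(C)(C)C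
F7 | step 10 | methyl (3S,4S)-3-[2,6-bis(tert-butyldimethylsilyloxy)phenyl]-2-{hydroxy[2-(tert-butyldimethylsilyloxy)-4-(methoxymethoxy)phenyl]methyl}-5-methyl-4-(trimethylsilyl)hex-5-enoate (mixture at the two new centres) | COC(=O)C(C(O)c1ccc(OCOC)cc1O[Si](C)(C)C(C)(C)C)[C@@H](c1c(O[Si](C)(C)C(C)(C)C)cccc1O[Si](C)(C)C(C)(C)C)[C@H]([Si](C)(C)C)C(C)=C
F8 | step 10 | 3-[(1S,2S)-1-[2,6-bis(tert-butyldimethylsilyloxy)phenyl]-3-methyl-2-(trimethylsilyl)but-3-en-1-yl]-4-hydroxy-7-(methoxymethoxy)-3,4-dihydro-2H-chromen-2-one (mixture at C3 and C4) | OC1c2ccc(OCOC)cc2OC(=O)C1[C@@H](c1c(O[Si](C)(C)C(C)(C)C)cccc1O[Si](C)(C)C(C)(C)C)[C@H]([Si](C)(C)C)C(C)=C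
F9 | step 23 | 2,4-bis(methoxymethoxy)benzaldehyde | O=Cc1ccc(OCOC)cc1OCOC
F10 | step 23 | [2,4-bis(methoxymethoxy)-3-(3-methylbut-2-en-1-yl)phenyl][(1R,2S,6S)-2-[3-[(E)-3-[2,4-bis(methoxymethoxy)phenyl]prop-2-enoyl]-2-hydroxy-6-(methoxymethoxy)phenyl]-6-[2,4-bis(methoxymethoxy)phenyl]-4-methylcyclohex-3-en-1-yl]methanone | CC(C)=CCc1c(OCOC)ccc(C(=O)[C@H]2[C@@H](c3c(O)c(C(=O)/C=C/c4ccc(OCOC)cc4OCOC)ccc3OCOC)C=C(C)C[C@@H]2c2ccc(OCOC)cc2OCOC)c1OCOC
F11 | step 23 | (2R)-8-[(1S,5S,6R)-6-[2,4-bis(methoxymethoxy)-3-(3-methylbut-2-en-1-yl)benzoyl]-5-[2,4-bis(methoxymethoxy)phenyl]-3-methylcyclohex-2-en-1-yl]-2-[2,4-bis(methoxymethoxy)phenyl]-7-(methoxymethoxy)-2,3-dihydro-4H-chromen-4-one | CC(C)=CCc1c(OCOC)ccc(C(=O)[C@H]2[C@@H](c3c(OCOC)ccc4c3O[C@@H](c3ccc(OCOC)cc3OCOC)CC4=O)C=C(C)C[C@@H]2c2ccc(OCOC)cc2OCOC)c1OCOC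
F12 | step 24 | heptakis(trimethylsilyl) ether of 41 | CC(C)=CCc1c(O[Si](C)(C)C)ccc(C(=O)[C@H]2[C@@H](c3c(O[Si](C)(C)C)ccc4c3O[C@H](c3ccc(O[Si](C)(C)C)cc3O[Si](C)(C)C)CC4=O)C=C(C)C[C@@H]2c2ccc(O[Si](C)(C)C)cc2O[Si](C)(C)C)c1O[Si](C)(C)C
A1 | alternative 1 | (2S,4S)-8-[(1S,5S,6R)-6-[2,4-bis(methoxymethoxy)-3-(3-methylbut-2-en-1-yl)benzoyl]-5-[2,4-bis(methoxymethoxy)phenyl]-3-methylcyclohex-2-en-1-yl]-2-[2-hydroxy-4-(methoxymethoxy)phenyl]-4-methoxy-7-(methoxymethoxy)chromane (2,4-cis) | CC(C)=CCc1c(OCOC)ccc(C(=O)[C@H]2[C@@H](c3c(OCOC)ccc4c3O[C@H](c3ccc(OCOC)cc3O)C[C@@H]4OC)C=C(C)C[C@@H]2c2ccc(OCOC)cc2OCOC)c1OCOC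
A2 | alternative 1 | 3-[(1S,5S,6R)-6-[2,4-bis(methoxymethoxy)-3-(3-methylbut-2-en-1-yl)benzoyl]-5-[2,4-bis(methoxymethoxy)phenyl]-3-methylcyclohex-2-en-1-yl]-2-hydroxy-4-(methoxymethoxy)benzaldehyde | CC(C)=CCc1c(OCOC)ccc(C(=O)[C@H]2[C@@H](c3c(OCOC)ccc(C=O)c3O)C=C(C)C[C@@H]2c2ccc(OCOC)cc2OCOC)c1OCOC
A3 | alternative 1 | 2-ethenyl-5-(methoxymethoxy)phenol | C=Cc1ccc(OCOC)cc1O
A4 | alternative 2 | [2,4-dihydroxy-3-(3-methylbut-2-en-1-yl)phenyl][(1R,2S,6S)-2-[2,6-bis(methoxymethoxy)-3-(2-methyl-1,3-dioxolan-2-yl)phenyl]-6-[2,4-bis(methoxymethoxy)phenyl]-4-methylcyclohex-3-en-1-yl]methanone | CC(C)=CCc1c(O)ccc(C(=O)[C@H]2[C@@H](c3c(OCOC)ccc(C4(C)OCCO4)c3OCOC)C=C(C)C[C@@H]2c2ccc(OCOC)cc2OCOC)c1O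
A5 | alternative 2 | 1-[(1R,2S,6S)-2-[2,6-bis(methoxymethoxy)-3-(2-methyl-1,3-dioxolan-2-yl)phenyl]-6-[2,4-bis(methoxymethoxy)phenyl]-4-methylcyclohex-3-en-1-yl]prop-2-yn-1-one | C#CC(=O)[C@H]1[C@@H](c2c(OCOC)ccc(C3(C)OCCO3)c2OCOC)C=C(C)C[C@@H]1c1ccc(OCOC)cc1OCOC
A6 | alternative 2 | 1-methoxy-2-(3-methylbut-2-en-1-yl)-1,3-bis(trimethylsilyloxy)buta-1,3-diene | COC(O[Si](C)(C)C)=C(CC=C(C)C)C(=C)O[Si](C)(C)C
A7 | alternative 3 | (1R,2S,6S)-2-[2,6-bis(methoxymethoxy)-3-(2-methyl-1,3-dioxolan-2-yl)phenyl]-6-[2,4-bis(methoxymethoxy)phenyl]-N-methoxy-N,4-dimethylcyclohex-3-ene-1-carboxamide | CON(C)C(=O)[C@H]1[C@@H](c2c(OCOC)ccc(C3(C)OCCO3)c2OCOC)C=C(C)C[C@@H]1c1ccc(OCOC)cc1OCOC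
A8 | alternative 3 | 3-[2,4-bis(methoxymethoxy)phenyl]-2-{1-[2,6-bis(methoxymethoxy)-3-(2-methyl-1,3-dioxolan-2-yl)phenyl]prop-2-en-1-yl}-N-methoxy-N,5-dimethylhex-5-enamide, configured as in A7 | CON(C)C(=O)[C@@H]([C@@H](c1c(OCOC)ccc(C2(C)OCCO2)c1OCOC)C=C)[C@@H](c1ccc(OCOC)cc1OCOC)CC(C)=C
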